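The retrosynthesis first removes the O13 ether, the oxiranes C1–O–C10 and C4–O–C5 and the C8 tiglate, then cuts the butenolide at C7=C11 and O6–C12. C5–H is traced to an enol triflate, and a reversed [3,3] shift (C2–C3 cut, C5–C10 joined) contracts the ten-membered ring.
Enabling feature: the two trans-oxiranes mask the (E,E)-1,5-diene C10(Me)=C1–C2–C3–C4(Me)=C5 of ring A (carbocycle C1–C10). Joining C5 to C10 turns ring A into a cyclohexane C5–C6–C7–C8–C9–C10 with a vinyl group (C1=C2) on C10 and an isopropenyl group (C3=C4, C15) on a C5 carbinol.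
Forward order: pyranose, then cyclohexanone (C9–C10 bond by Ferrier carbocyclisation), C10 quaternary centre (vinyl first, methyl last), C5 carbinol, ring A by oxy-Cope ring expansion, butenolide ring B by intramolecular Horner–Wadsworth–Emmons closure with a phosphonate that already carries C13–O, tiglate, and the two oxiranes.
Stereochemistry: C6 and C8 are C4 and C2 of D-glucose. The transient centres C5 and C10 serve only to fix both ring alkenes as E through a chair transition state.
C1, C10, C4 and C5 of the target come from peracid attack on the outer faces of the crown conformer of the (E,E)-diene.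
Key step: step 13

Remark: carbocycles carry germacrane numbering (glucose C1, C2, C3, C4, C5, C6 become C9, C8, C7, C6, C5, C10); TBS = tert-butyldimethylsilyl, TES = triethylsilyl, PMB = 4-methoxybenzyl, Tf = trifluoromethanesulfonyl; the phosphonate carbon C11 is carried as an epimer mixture until it becomes trigonal.

Step 1
Reactants: 1 methyl α-D-glucopyranoside
Product: 2 methyl 4,6-O-[(R)-4-methoxybenzylidene]-α-D-glucopyranoside
Conditions: 4-MeOC6H4CH(OMe)2, camphorsulfonic acid (cat.), DMF, 55 °C, reduced pressure
Reagents that add atoms: 4-methoxybenzaldehyde dimethyl acetal, COc1ccc(cc1)C(OC)OC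
Why: Acid-catalysed transacetalisation under thermodynamic control engages only the O4/O6 pair in a trans-fused 1,3-dioxane, and the new acetal carbon settles as the R epimer with the aryl group equatorial.

Step 2
Reactants: 2 methyl 4,6-O-[(R)-4-methoxybenzylidene]-α-D-glucopyranoside
Product: 3 methyl 2-O-TBS-4,6-O-[(R)-4-methoxybenzylidene]-α-D-glucopyranoside
Conditions: TBSCl (1.1 equiv), imidazole, DMF, 0 °C to rt
Reagents that add atoms: tert-butyldimethylsilyl chloride, CC(C)(C)[Si](C)(C)Cl
Why: Regioselective silylation of a diol: O2–H, activated by the neighbouring anomeric centre and less crowded than O3–H next to the acetal ring, should take up the single equivalent of silyl chloride.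

Step 3
Reactants: 3 methyl 2-O-TBS-4,6-O-[(R)-4-methoxybenzylidene]-α-D-glucopyranoside
Product: 4 methyl 2-O-TBS-3-O-TES-4,6-O-[(R)-4-methoxybenzylidene]-α-D-glucopyranoside
Conditions: TESOTf, 2,6-lutidine, CH2Cl2, −78 to 0 °C
Reagents that add atoms: triethylsilyl trifluoromethanesulfonate, CC[Si](CC)(CC)OS(=O)(=O)C(F)(F)F
Why: Silylation with a silyl triflate and a hindered pyridine base caps the crowded O3–H at low temperature and avoids the alkoxide conditions under which the O2 silyl group could migrate.

Step 4
Reactants: 4 methyl 2-O-TBS-3-O-TES-4,6-O-[(R)-4-methoxybenzylidene]-α-D-glucopyranoside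
Product: 5 methyl 2-O-TBS-3-O-TES-4-O-PMB-α-D-glucopyranoside
Conditions: i-Bu2AlH, CH2Cl2, −78 to 0 °C
Reagents that add atoms: none
Why: Regioselective reductive opening of a 4-methoxybenzylidene acetal: aluminium binds the less hindered O6, the C–O6 bond ionises and hydride quenches the oxocarbenium ion, so the PMB ether stays on O4 and the primary alcohol is set free.

Step 5
Reactants: 5 methyl 2-O-TBS-3-O-TES-4-O-PMB-α-D-glucopyranoside
Product: 6 methyl 6-deoxy-6-iodo-2-O-TBS-3-O-TES-4-O-PMB-α-D-glucopyranoside
Conditions: I2, PPh3, imidazole, toluene, rt to 50 °C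
Reagents that add atoms: iodine, II
Why: Garegg–Samuelsson iodination (Appel type) converts the only free, primary hydroxyl into the iodide by SN2 displacement of its oxyphosphonium salt, with imidazole keeping the medium neutral for the silyl ethers.

Step 6
Reactants: 6 methyl 6-deoxy-6-iodo-2-O-TBS-3-O-TES-4-O-PMB-α-D-glucopyranoside
Product: 7 methyl 6-deoxy-2-O-TBS-3-O-TES-4-O-PMB-α-D-xylo-hex-5-enopyranoside
Conditions: t-BuOK, THF, 0 °C
Reagents that add atoms: none
Why: E2 dehydrohalogenation removes H5 and iodide to give the exocyclic enol ether, the standard substrate of the carbocyclisation, and no other β-hydrogen is available.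

Step 7
Reactants: 7 methyl 6-deoxy-2-O-TBS-3-O-TES-4-O-PMB-α-D-xylo-hex-5-enopyranoside
Product: 8 C9-hydroxy cyclohexan-5-one with equatorial C6-OPMB C7-OTES C8-OTBS (C9-OH axial)
Conditions: Hg(OCOCF3)2 (10 mol %), acetone/H2O 4:1, rt
Reagents that add atoms: water, O
Why: Ferrier carbocyclisation: catalytic oxymercuration of the enol ether, collapse of the hemiketal with loss of methanol and intramolecular aldol addition of the C10 mercurio-enolate to the C9 aldehyde forge the C9–C10 bond, while the C6–C8 centres are untouched and the new C9 carbinol (expected axial) is erased in the next step.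

Step 8
Reactants: 8 C9-hydroxy cyclohexan-5-one with equatorial C6-OPMB C7-OTES C8-OTBS (C9-OH axial)
Product: 10 cyclohex-9-en-5-one with C6-OPMB C7-OTES C8-OTBS, via mesylate 9 (not isolated)
Conditions: MsCl, Et3N, CH2Cl2, 0 °C
Reagents that add atoms: none
Why: Mesylation and E1cB elimination of the β-mesyloxy ketone by triethylamine give the conjugated enone, a routine follow-up of the carbocyclisation that is run cold to spare the C6 and C7 ethers.

Step 9
Reactants: 10 cyclohex-9-en-5-one with C6-OPMB C7-OTES C8-OTBS
Product: 11 C10-iodo enone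
Conditions: I2, pyridine/CH2Cl2, 0 °C to rt
Reagents that add atoms: iodine, II
Why: α-Iodination of an enone by the pyridine addition–iodination–elimination sequence (Baylis–Hillman-type mechanism) works on β-unsubstituted cyclohexenones such as 10 and touches no stereocentre.

Step 10
Reactants: 11 C10-iodo enone; 12 tributyl(vinyl)stannane
Product: 13 C10-vinyl enone
Conditions: PdCl2(PhCN)2 (5 mol %), AsPh3, CuI, NMP, rt
Reagents that add atoms: none
Why: Stille coupling of an α-iodoenone under ligand-accelerated, copper-assisted conditions runs at room temperature, which limits Diels–Alder dimerisation of the cross-conjugated dienone.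

Step 11
Reactants: 13 C10-vinyl enone
Product: 15 C10-methyl C10-vinyl cyclohexan-5-one (methyl axial; vinyl equatorial cis to O8), via lithium dienolate 14 (not isolated)
Conditions: LiBH(s-Bu)3, THF, −78 °C; then MeI, DMPU, −78 to −20 °C
Reagents that add atoms: iodomethane, CI
Why: Conjugate reduction–enolate alkylation: the hindered borohydride adds hydride to the unsubstituted C9, and the regiodefined dienolate is methylated at its α-carbon C10 along the axial trajectory that leads directly to the chair with three equatorial ethers, so the methyl group should end axial and the vinyl group equatorial, cis to O8.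

Step 12
Reactants: 15 C10-methyl C10-vinyl cyclohexan-5-one; 16 isopropenylmagnesium bromide
Product: 17 C5-isopropenyl C10-methyl C10-vinyl cyclohexan-5-ol with C6-OPMB C7-OTES C8-OTBS (OH axial cis to O6; isopropenyl equatorial trans to vinyl)
Conditions: LaCl3·2LiCl, THF, −78 to −20 °C
Reagents that add atoms: none
Why: Chelation-controlled Grignard 1,2-addition (Cram cyclic model): the Lewis acidic metal bridges the C5 carbonyl oxygen and the equatorial O6 ether and suppresses enolisation, and the branched alkenyl nucleophile should enter along the equatorial path on the side of C6–H, away from the axial hydrogens on C7 and C9, which places the hydroxyl axial (cis to O6) and the isopropenyl group equatorial, trans to the vinyl group.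

Step 13
Reactants: 17 C5-isopropenyl C10-methyl C10-vinyl cyclohexan-5-ol
Product: 20 ten-membered 1(10)E-dienyl C5 triflate with C3 trans to C6 and C6-OPMB C7-OTES C8-OTBS, via potassium alkoxide 18 (not isolated), via potassium enolate 19 (not isolated)
Conditions: KN(SiMe3)2, 18-crown-6, THF, 0 °C to rt; then PhNTf2, −78 to 0 °C
Reagents that add atoms: N-phenylbis(trifluoromethanesulfonimide), O=S(=O)(N(c1ccccc1)S(=O)(=O)C(F)(F)F)C(F)(F)F
Why: Deprotonation of the tertiary C5 carbinol gives the loosely paired alkoxide 18, whose oxido group weakens the C5–C10 bond and triggers a concerted [3,3]-sigmatropic shift in which C2 bonds to C3 while C5–C10 breaks; this is the anionic oxy-Cope rearrangement of a trans-1,2-dialkenylcyclohexanol, the standard entry to (E)-cyclodec-5-enone enolates. The ten-membered ring is not closed end to end but arises by four-atom expansion of the cyclohexane, so neither high dilution nor a macrocyclisation entropy penalty is involved. No stereocentre is created: C5 and C10 become trigonal, and the chair-like six-centre transition state, in which vinyl, isopropenyl and the ring bonds C10–C9 and C5–C6 are all equatorial, translates their trans relationship into the E C1=C10 alkene and into enolate 19 with C3 trans to C6. The three equatorial ethers at C6, C7 and C8 hold the cyclohexane in exactly this chair, with the C10 methyl group and the oxido group axial and antiperiplanar, so the reactive conformer is the ground state. The step needs the tetrasubstituted C4=C5 enolate to be captured before proton transfer to C6 can start loss of the C7 silyloxy group, which is why PhNTf2 is added cold as soon as the shift is complete and why O6 carries an ether that cannot migrate to O5. O-Sulfonylation then fixes the regiochemistry and the geometry of the enolate in triflate 20.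

Step 14
Reactants: 20 ten-membered dienyl C5 triflate
Product: 21 (1(10)E,4E)-germacradiene with C6-OPMB C7-OTES C8-OTBS
Conditions: Pd(OAc)2 (5 mol %), PPh3 (10 mol %), HCO2H, Et3N, DMF, 45 °C
Reagents that add atoms: none
Why: Palladium-catalysed formate reduction of an enol triflate: oxidative addition to zerovalent palladium formed in situ, exchange for formate, decarboxylation and reductive elimination replace the triflate by hydrogen with retention, so the C4=C5 alkene emerges E.

Step 15
Reactants: 21 (1(10)E,4E)-germacradiene with C6-OPMB C7-OTES C8-OTBS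
Product: 22 germacradien-6-ol with C7-OTES C8-OTBS
Conditions: DDQ, CH2Cl2/pH 7 phosphate buffer, 0 °C
Reagents that add atoms: none
Why: Oxidative cleavage of the PMB ether by DDQ (hydride abstraction, hydrolysis of the oxocarbenium ion) is orthogonal to both silyl ethers and is run cold and buffered so that the acid-sensitive 1,5-diene and the new allylic alcohol are not affected.

Step 16
Reactants: 23 methyl 2-(dimethoxyphosphoryl)acrylate; 24 4-methoxybenzyl alcohol
Product: 25 methyl 2-(dimethoxyphosphoryl)-3-(4-methoxybenzyloxy)propanoate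
Conditions: t-BuOK (10 mol %), THF, 0 °C
Reagents that add atoms: none
Why: Base-catalysed oxa-Michael addition of an alkoxide to a vinylphosphonate doubly activated by ester and phosphoryl groups installs C13 with its oxygen already protected, and C11 is formed as a racemate, which is irrelevant because it becomes trigonal later.

Step 17
Reactants: 25 methyl 2-(dimethoxyphosphoryl)-3-(4-methoxybenzyloxy)propanoate
Product: 26 2-(dimethoxyphosphoryl)-3-(4-methoxybenzyloxy)propanoic acid
Conditions: LiOH (1.05 equiv), THF/H2O, 0 °C; then 1 M HCl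
Reagents that add atoms: lithium hydroxide, [Li+].[OH-]
Why: Saponification of the carboxylic methyl ester is much faster than attack on the phosphonate methyl esters, and at 0 °C with one equivalent of hydroxide retro-Michael loss of the alkoxide should stay negligible.

Step 18
Reactants: 22 germacradien-6-ol with C7-OTES C8-OTBS; 26 2-(dimethoxyphosphoryl)-3-(4-methoxybenzyloxy)propanoic acid
Product: 27 C6 phosphonopropanoate ester with C7-OTES C8-OTBS
Conditions: EDC·HCl, DMAP (cat.), CH2Cl2, 0 °C to rt
Reagents that add atoms: none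
Why: Carbodiimide esterification with DMAP (Steglich type) acylates the only free hydroxyl, O6, with retention at C6.

Step 19
Reactants: 27 C6 phosphonopropanoate ester with C7-OTES C8-OTBS
Product: 28 C7 alcohol (C6 phosphonopropanoate; C8-OTBS)
Conditions: pyridinium p-toluenesulfonate (cat.), MeOH/CH2Cl2, 0 °C
Reagents that add atoms: none
Why: Acid-catalysed methanolysis distinguishes silyl ethers by size: the secondary TES ether is cleaved far faster than the TBS ether, and the medium is too weakly acidic to protonate the ring alkenes.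

Step 20
Reactants: 28 C7 alcohol (C6 phosphonopropanoate; C8-OTBS)
Product: 30 germacra-1(10),4,7(11)-trien-12,6-olide with C8-OTBS C13-OPMB, via keto phosphonate 29 (not isolated)
Conditions: Dess–Martin periodinane, CH2Cl2, 0 °C to rt; filtrate concentrated, then LiCl, i-Pr2NEt, MeCN, 0 °C to rt
Reagents that add atoms: none
Why: Dess–Martin oxidation gives the C7 ketone, and intramolecular Horner–Wadsworth–Emmons olefination under Masamune–Roush conditions closes the five-membered butenolide (C7=C11) faster than the stabilised carbanion can expel the poor PMB-oxide leaving group or the mild amine base can epimerise C6 or C8.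

Step 21
Reactants: 30 germacra-1(10),4,7(11)-trien-12,6-olide with C8-OTBS C13-OPMB
Product: 31 C8 alcohol of the trienolide (C13-OPMB)
Conditions: Bu4NF/AcOH 1:1, THF, 0 °C to rt
Reagents that add atoms: none
Why: Fluoride desilylation buffered with acetic acid removes the TBS group without generating a base strong enough to deprotonate the γ-position C6 of the butenolide, and the PMB ether at O13 is inert.

Step 22
Reactants: 31 C8 alcohol of the trienolide (C13-OPMB); 32 tiglic acid
Product: 33 C8 tiglate of the trienolide (C13-OPMB)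
Conditions: DCC, DMAP (cat.), CH2Cl2, rt
Reagents that add atoms: none
Why: Steglich esterification of the free C8 hydroxyl proceeds with retention at C8 while O13 is still masked, and the E geometry of tiglic acid, the more stable isomer, is not at risk.

Step 23
Reactants: 33 C8 tiglate of the trienolide (C13-OPMB)
Product: 34 1β,10α:4α,5β-diepoxide (C8 tiglate; C13-OPMB)
Conditions: mCPBA (2.3 equiv), NaHCO3, CH2Cl2, 0 °C
Reagents that add atoms: 3-chloroperoxybenzoic acid, OOC(=O)c1cccc(Cl)c1
Why: Prilezhaev epoxidation is chemoselective for the two electron-rich trisubstituted ring alkenes over the conjugated tiglate and butenolide alkenes, it is stereospecific (E alkenes give trans-oxiranes), and attack on the exposed outer faces of the crown conformer, in which both ring methyl groups point to the face opposite to O6 and O8, should set 1R,10R and 4R,5R.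

Step 24
Reactants: 34 1β,10α:4α,5β-diepoxide (C8 tiglate; C13-OPMB)
Product: 35 CNP0111480.1
Conditions: DDQ, CH2Cl2/pH 7 phosphate buffer, 0 °C to rt
Reagents that add atoms: none
Why: DDQ cleaves the remaining PMB ether under neutral buffered conditions that leave the oxiranes, the tiglate and the butenolide intact and cannot oxidise the electron-poor allylic alcohol.

Compound list
1 | methyl α-D-glucopyranoside | OC[C@H]1O[C@H](OC)[C@H](O)[C@@H](O)[C@@H]1O | starting material
2 | methyl 4,6-O-[(R)-4-methoxybenzylidene]-α-D-glucopyranoside | COc1ccc(cc1)[C@@H]1OC[C@H]2O[C@H](OC)[C@H](O)[C@@H](O)[C@@H]2O1 | intermediate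
3 | methyl 2-O-TBS-4,6-O-[(R)-4-methoxybenzylidene]-α-D-glucopyranoside | COc1ccc(cc1)[C@@H]1OC[C@H]2O[C@H](OC)[C@H](O[Si](C)(C)C(C)(C)C)[C@@H](O)[C@@H]2O1 | intermediate
4 | methyl 2-O-TBS-3-O-TES-4,6-O-[(R)-4-methoxybenzylidene]-α-D-glucopyranoside | COc1ccc(cc1)[C@@H]1OC[C@H]2O[C@H](OC)[C@H](O[Si](C)(C)C(C)(C)C)[C@@H](O[Si](CC)(CC)CC)[C@@H]2O1 | intermediate
5 | methyl 2-O-TBS-3-O-TES-4-O-PMB-α-D-glucopyranoside | OC[C@H]1O[C@H](OC)[C@H](O[Si](C)(C)C(C)(C)C)[C@@H](O[Si](CC)(CC)CC)[C@@H]1OCc1ccc(OC)cc1 | intermediate
6 | methyl 6-deoxy-6-iodo-2-O-TBS-3-O-TES-4-O-PMB-α-D-glucopyranoside | IC[C@H]1O[C@H](OC)[C@H](O[Si](C)(C)C(C)(C)C)[C@@H](O[Si](CC)(CC)CC)[C@@H]1OCc1ccc(OC)cc1 | intermediate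
7 | methyl 6-deoxy-2-O-TBS-3-O-TES-4-O-PMB-α-D-xylo-hex-5-enopyranoside | C=C1O[C@H](OC)[C@H](O[Si](C)(C)C(C)(C)C)[C@@H](O[Si](CC)(CC)CC)[C@@H]1OCc1ccc(OC)cc1 | intermediate
8 | cyclohexanone with C5=O, equatorial C6-OPMB, C7-OTES and C8-OTBS, axial C9-OH cis to O8, C10H2 | O=C1C[C@H](O)[C@H](O[Si](C)(C)C(C)(C)C)[C@@H](O[Si](CC)(CC)CC)[C@@H]1OCc1ccc(OC)cc1 | intermediate
9 | C9 methanesulfonate of 8 | O=C1C[C@H](OS(C)(=O)=O)[C@H](O[Si](C)(C)C(C)(C)C)[C@@H](O[Si](CC)(CC)CC)[C@@H]1OCc1ccc(OC)cc1 | intermediate
10 | enone with C5=O, C9=C10, C6-OPMB, C7-OTES, C8-OTBS (gluco pattern) | O=C1C=C[C@H](O[Si](C)(C)C(C)(C)C)[C@@H](O[Si](CC)(CC)CC)[C@@H]1OCc1ccc(OC)cc1 | intermediate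
11 | C10-iodo derivative of enone 10 | O=C1C(I)=C[C@H](O[Si](C)(C)C(C)(C)C)[C@@H](O[Si](CC)(CC)CC)[C@@H]1OCc1ccc(OC)cc1 | intermediate
12 | tributyl(vinyl)stannane | C=C[Sn](CCCC)(CCCC)CCCC | starting material
13 | C10-vinyl derivative of enone 10 | O=C1C(C=C)=C[C@H](O[Si](C)(C)C(C)(C)C)[C@@H](O[Si](CC)(CC)CC)[C@@H]1OCc1ccc(OC)cc1 | intermediate
14 | lithium C5=C10 dienolate bearing the C10 vinyl group | [Li+].[O-]C1=C(C=C)C[C@H](O[Si](C)(C)C(C)(C)C)[C@@H](O[Si](CC)(CC)CC)[C@@H]1OCc1ccc(OC)cc1 | intermediate
15 | C10-methyl C10-vinyl cyclohexan-5-one, methyl axial, vinyl equatorial and cis to O8 | O=C1[C@](C)(C=C)C[C@H](O[Si](C)(C)C(C)(C)C)[C@@H](O[Si](CC)(CC)CC)[C@@H]1OCc1ccc(OC)cc1 | intermediate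
16 | isopropenylmagnesium bromide | C=C(C)[Mg]Br | starting material
17 | C5-isopropenyl C10-methyl C10-vinyl cyclohexan-5-ol, OH axial and cis to O6, isopropenyl and vinyl trans-diequatorial, C6-OPMB, C7-OTES, C8-OTBS | O[C@]1(C(C)=C)[C@](C)(C=C)C[C@H](O[Si](C)(C)C(C)(C)C)[C@@H](O[Si](CC)(CC)CC)[C@@H]1OCc1ccc(OC)cc1 | intermediate
18 | potassium C5 alkoxide of 17 | [K+].[O-][C@]1(C(C)=C)[C@](C)(C=C)C[C@H](O[Si](C)(C)C(C)(C)C)[C@@H](O[Si](CC)(CC)CC)[C@@H]1OCc1ccc(OC)cc1 | intermediate
19 | ten-membered potassium C4=C5 enolate, C1=C10 E, C3 trans to C6 | CC(C)(C)[Si](C)(C)O[C@H]1C/C(C)=C/CC/C(C)=C(\[O-])[C@@H](OCc2ccc(OC)cc2)[C@@H]1O[Si](CC)(CC)CC.[K+] | intermediate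
20 | ten-membered dienyl C5 triflate, C1=C10 E, C3 trans to C6, C6-OPMB, C7-OTES, C8-OTBS | CC(C)(C)[Si](C)(C)O[C@H]1C/C(C)=C/CC/C(C)=C(\OS(=O)(=O)C(F)(F)F)[C@@H](OCc2ccc(OC)cc2)[C@@H]1O[Si](CC)(CC)CC | intermediate
21 | (1(10)E,4E)-germacradiene with C6-OPMB, C7-OTES, C8-OTBS | CC(C)(C)[Si](C)(C)O[C@H]1C/C(C)=C/CC/C(C)=C/[C@@H](OCc2ccc(OC)cc2)[C@@H]1O[Si](CC)(CC)CC | intermediate
22 | (1(10)E,4E)-germacradien-6-ol with C7-OTES, C8-OTBS | CC(C)(C)[Si](C)(C)O[C@H]1C/C(C)=C/CC/C(C)=C/[C@@H](O)[C@@H]1O[Si](CC)(CC)CC | intermediate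
23 | methyl 2-(dimethoxyphosphoryl)acrylate | C=C(C(=O)OC)P(=O)(OC)OC | starting material
24 | 4-methoxybenzyl alcohol | COc1ccc(CO)cc1 | starting material
25 | methyl 2-(dimethoxyphosphoryl)-3-(4-methoxybenzyloxy)propanoate (racemic) | COC(=O)C(COCc1ccc(OC)cc1)P(=O)(OC)OC | intermediate
26 | 2-(dimethoxyphosphoryl)-3-(4-methoxybenzyloxy)propanoic acid (racemic) | OC(=O)C(COCc1ccc(OC)cc1)P(=O)(OC)OC | intermediate
27 | C6 ester of 22 with acid 26 (C11 epimers), C7-OTES, C8-OTBS | CC(C)(C)[Si](C)(C)O[C@H]1C/C(C)=C/CC/C(C)=C/[C@@H](OC(=O)C(COCc2ccc(OC)cc2)P(=O)(OC)OC)[C@@H]1O[Si](CC)(CC)CC | intermediate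
28 | C7 alcohol obtained from 27 (C11 epimers), C8-OTBS | CC(C)(C)[Si](C)(C)O[C@H]1C/C(C)=C/CC/C(C)=C/[C@@H](OC(=O)C(COCc2ccc(OC)cc2)P(=O)(OC)OC)[C@@H]1O | intermediate
29 | C7 ketone obtained from 28 (C11 epimers) | CC(C)(C)[Si](C)(C)O[C@H]1C/C(C)=C/CC/C(C)=C/[C@@H](OC(=O)C(COCc2ccc(OC)cc2)P(=O)(OC)OC)C1=O | intermediate
30 | (1(10)E,4E)-germacra-1(10),4,7(11)-trien-12,6α-olide with 8α-OTBS and 13-OPMB | CC(C)(C)[Si](C)(C)O[C@H]1C/C(C)=C/CC/C(C)=C/[C@H]2OC(=O)C(COCc3ccc(OC)cc3)=C12 | intermediate
31 | 8α-hydroxy trienolide with 13-OPMB | O[C@H]1C/C(C)=C/CC/C(C)=C/[C@H]2OC(=O)C(COCc3ccc(OC)cc3)=C12 | intermediate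
32 | tiglic acid | C/C=C(\C)C(=O)O | starting material
33 | 8α-tigloyloxy trienolide with 13-OPMB | C/C=C(\C)C(=O)O[C@H]1C/C(C)=C/CC/C(C)=C/[C@H]2OC(=O)C(COCc3ccc(OC)cc3)=C12 | intermediate
34 | 8α-tigloyloxy-1β,10α:4α,5β-diepoxygermacr-7(11)-en-12,6α-olide 13-PMB ether | C/C=C(\C)C(=O)O[C@H]1C[C@@]2(C)O[C@@H]2CC[C@@]2(C)O[C@@H]2[C@H]2OC(=O)C(COCc3ccc(OC)cc3)=C12 | intermediate
35 | CNP0111480.1, 8α-tigloyloxy-13-hydroxy-1β,10α:4α,5β-diepoxygermacr-7(11)-en-12,6α-olide (1R,4R,5R,6S,8S,10R) | C/C=C(\C)C(=O)O[C@H]1C[C@@]2(C)O[C@@H]2CC[C@@]2(C)O[C@@H]2[C@H]2OC(=O)C(CO)=C12 | target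

Total step count: 24. Longest linear sequence: 22 steps (steps 1–15 and 18–24; steps 16 and 17 form the side branch to acid 26).

Steps most likely to fail

**Step 12.** The axial C10 methyl group lies beside the equatorial approach path. The nucleophile may therefore be diverted to the opposite face and deliver the cis-dialkenyl carbinol, which would lead to a Z ring alkene, or the reagent may merely enolise C6–H. The fallback removes the dependence on this face by letting oxygen, not carbon, arrive at C5. It sets out from ketone 15.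
- Addition of 16 promoted by CeCl3, taken whatever its facial outcome, gives the C5-epimeric carbinol F1, alone or mixed with 17.
- Burgess dehydration, for which C6–H is the only β-hydrogen, gives the 6-(4-methoxybenzyloxy) diene F2.
- Dimethyldioxirane at −78 °C epoxidises the electron-rich C5=C6 enol ether from the face opposite to the axial C10 methyl group and the C7 silyloxy group, giving the epoxy ether F3.
- LiBHEt3 opens F3 at the acetal carbon C6 with inversion. This restores the equatorial C6 ether, leaves the C5 oxygen axial and returns the route at carbinol 17.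

**Step 13.** The shift may be sluggish, or proton transfer within the potassium enolate before sulfonylation may start loss of the C7 silyloxy group and erode the enolate geometry. The fallback is the base-free siloxy-Cope variant. It sets out from carbinol 17.
- Trimethylsilyl triflate and 2,6-lutidine give the trimethylsilyl ether F4.
- Thermolysis in degassed o-xylene in a sealed tube at about 200 °C passes through the same chair and gives the ten-membered trimethylsilyl enol ether F5, which can be purified.
- MeLi in THF at 0 °C cleaves the Si–O bond to the lithium enolate F6, free of any amine proton shuttle.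
- PhNTf2 converts F6 into triflate 20, where the route is rejoined.

**Step 23.** Facial selectivity may be poor at one of the two ring alkenes if a second ring conformer is populated. The first-formed oxirane may also suffer transannular opening by the carboxylic acid. The fallback replaces substrate control by reagent control. It sets out from tiglate 33 and returns at diepoxide 34. A Shi epoxidation with the D-fructose-derived ketone, KHSO5 and K2CO3 buffer in MeCN/dimethoxymethane/H2O at 0 °C is used. Its known sense for E-trisubstituted alkenes (R,R) matches both oxiranes, the medium is never acidic, and no new compound is made on the way.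

Further compounds
F1 | step 12 | C5 epimer of carbinol 17 (OH equatorial, isopropenyl axial and cis to vinyl) | O[C@@]1(C(C)=C)[C@](C)(C=C)C[C@H](O[Si](C)(C)C(C)(C)C)[C@@H](O[Si](CC)(CC)CC)[C@@H]1OCc1ccc(OC)cc1
F2 | step 12 | C5-isopropenyl C6-(4-methoxybenzyloxy) cyclohex-5-ene with C7-OTES, C8-OTBS, C10 methyl and vinyl | CC(=C)C=1[C@](C)(C=C)C[C@H](O[Si](C)(C)C(C)(C)C)[C@@H](O[Si](CC)(CC)CC)C=1OCc1ccc(OC)cc1
F3 | step 12 | C5–C6 epoxy ether of F2, oxirane oxygen on the face opposite to the C10 methyl group | CC(=C)[C@@]12[C@](C)(C=C)C[C@H](O[Si](C)(C)C(C)(C)C)[C@@H](O[Si](CC)(CC)CC)[C@]1(OCc1ccc(OC)cc1)O2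
F4 | step 13 | C5 trimethylsilyl ether of carbinol 17 | C[Si](C)(C)O[C@]1(C(C)=C)[C@](C)(C=C)C[C@H](O[Si](C)(C)C(C)(C)C)[C@@H](O[Si](CC)(CC)CC)[C@@H]1OCc1ccc(OC)cc1
F5 | step 13 | ten-membered C5 trimethylsilyl enol ether, C1=C10 E, C3 trans to C6 | CC(C)(C)[Si](C)(C)O[C@H]1C/C(C)=C/CC/C(C)=C(\O[Si](C)(C)C)[C@@H](OCc2ccc(OC)cc2)[C@@H]1O[Si](CC)(CC)CC
F6 | step 13 | ten-membered lithium C4=C5 enolate, C1=C10 E, C3 trans to C6 | CC(C)(C)[Si](C)(C)O[C@H]1C/C(C)=C/CC/C(C)=C(\[O-])[C@@H](OCc2ccc(OC)cc2)[C@@H]1O[Si](CC)(CC)CC.[Li+]
F0 | step 23 | none | none
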